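**Plan**
- Retrosynthesis: the three phenols are masked as methyl ethers; the butenolide is cut at its lactone C–O bond and at the C=C bond to the arylacetic carbon; the furan is cut at its C2–O bond; the central ring is cut at the C(=O)–C(Ph) bond and at the bond from benzofuran C3 to the butenolide β-carbon.
- Enabling feature: read round the central six-membered ring, the atoms benzofuran C3–benzofuran C2(O)–ketone C and C(Ph)–C(O, lactone)–butenolide β-C are two aryl–C–C(O)–C(O) arylpyruvate units joined head to tail. Together they already stand at the oxidation level of a 2,5-dihydroxy-1,4-benzoquinone.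
- Forward: a coumarin is built as a temporary ring (its lactone is the acyl donor, its enol oxygen the tether, its ring oxygen the later furan oxygen); the tethered enol ester then gives the central ring by double acyl transfer; the furan follows by cyclodehydration, the butenolide by Perkin-type condensation, and demethylation ends the route.
- Stereochemistry: the target has no stereocentre and no stereogenic double bond; the Z enol ether geometry of the tethered precursor is consumed in the key step.

Key step: step 5

Remark: the target is taken as the achiral constitution given by the SMILES; the hydroxyquinones are drawn as one of their equivalent tautomers.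

**Step 1**
Reactants: 1 2-hydroxy-4,5-dimethoxybenzaldehyde; 2 N-acetylglycine
Product: 3 3-acetamido-6,7-dimethoxy-2H-chromen-2-one
Conditions: Ac2O, NaOAc, 110 °C
Reagents that add atoms: none
Why: Erlenmeyer–Plöchl azlactone condensation of the aldehyde with N-acetylglycine, followed in the same flask by attack of the ortho phenol on the azlactone carbonyl, is the standard Perkin-type entry to 3-acetamidocoumarins from salicylaldehydes.

**Step 2**
Reactants: 3 3-acetamido-6,7-dimethoxy-2H-chromen-2-one
Product: 4 3-hydroxy-6,7-dimethoxy-2H-chromen-2-one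
Conditions: 3 M aq. HCl, reflux
Reagents that add atoms: water, O
Why: Acid hydrolysis of the enamide (amide cleavage, then hydrolysis of the enamine tautomer) is the standard way from 3-acetamidocoumarins to 3-hydroxycoumarins, the enol lactones of ortho-hydroxyarylpyruvic acids; the aryl methyl ethers and the lactone should survive aqueous HCl.

**Step 3**
Reactants: 5 phenylpyruvic acid
Product: 7 (Z)-2-[(tert-butyldimethylsilyl)oxy]-3-phenylprop-2-enoic acid, via bis-silyl derivative 6 (not isolated)
Conditions: TBSCl (2.3 equiv), imidazole, DMF, rt; then AcOH/THF/H2O, 0 °C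
Reagents that add atoms: tert-butyldimethylsilyl chloride, CC(C)(C)[Si](C)(C)Cl
Why: Phenylpyruvic acid reacts as its Z enol, so silylation should give the Z silyl enol ether silyl ester 6, and the much more labile silyl ester is then hydrolysed selectively (standard O-silylation and silyl ester cleavage).

**Step 4**
Reactants: 4 3-hydroxy-6,7-dimethoxy-2H-chromen-2-one; 7 (Z)-2-[(tert-butyldimethylsilyl)oxy]-3-phenylprop-2-enoic acid
Product: 8 6,7-dimethoxy-2-oxo-2H-chromen-3-yl (Z)-2-[(tert-butyldimethylsilyl)oxy]-3-phenylprop-2-enoate
Conditions: DCC, DMAP (cat.), CH2Cl2, 0 °C to rt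
Reagents that add atoms: none
Why: Steglich esterification; the enol hydroxyl of 4 is acidic and phenol-like and should be acylated readily, while the silyl enol ether and the coumarin lactone are inert to DCC and DMAP.

**Step 5**
Reactants: 8 6,7-dimethoxy-2-oxo-2H-chromen-3-yl (Z)-2-[(tert-butyldimethylsilyl)oxy]-3-phenylprop-2-enoate
Product: 12 2,5-dihydroxy-3-(2-hydroxy-4,5-dimethoxyphenyl)-6-phenylcyclohexa-2,5-diene-1,4-dione, via free enol ester 9 (not isolated), via pyrandione 10 (not isolated), via seco methyl ester 11 (not isolated)
Conditions: Bu4NF (1.1 equiv), THF, −40 to 0 °C; then NaOMe (4 equiv), MeOH, 50 °C; then 1 M HCl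
Reagents that add atoms: none
Why: Proposed new method: fluoride should remove the silyl group of 8 and free the phenylpyruvate enolate of 9, whose benzylic carbon should acylate itself on the coumarin lactone carbonyl (an aryl ester) with loss of the aryloxide to give pyrandione 10 (first C–C bond, C(Ph)–C=O); methoxide should then open the enol lactone of 10 to methyl ester 11, in which the arylpyruvate enolate released from the enol oxygen closes the carbocycle by Dieckmann condensation onto the ester (second C–C bond, from the aryl-bearing carbon to the former phenylpyruvate carboxyl carbon), with the 2,5-dihydroxyquinone dianion of 12 as thermodynamic sink. The closest known reaction types are the Claisen and Dieckmann condensations, the methoxide-induced rearrangement of ylidene butenolides into cyclopentene-1,3-diones (enol lactone opening, then C-acylation by the new ester) and the head-to-tail dimerisation of two arylpyruvates by which terphenylquinones arise in nature; no redox change is needed. Both closures are 6-exo-trig attacks of an enolate carbon on an ester carbonyl, the first giving the pyran ring of 10 and the second the carbocycle of 12. No stereocentre is formed, and the Z geometry of the enol ether is lost. The step needs crossed head-to-tail union of the two different C3 units and C-acylation instead of aldol addition or homodimerisation; the ester tether and the complementary activation in 8 (one latent enolate, one aryl-ester acyl donor) should secure the first bond, and the second is intramolecular once 10 has formed. Methoxide is added only after the first acyl transfer, so that its attack on the tether ester opens a ring productively and does not separate the two halves.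

**Step 6**
Reactants: 12 2,5-dihydroxy-3-(2-hydroxy-4,5-dimethoxyphenyl)-6-phenylcyclohexa-2,5-diene-1,4-dione
Product: 13 2-hydroxy-7,8-dimethoxy-3-phenyldibenzo[b,d]furan-1,4-dione
Conditions: H2SO4 (cat.), AcOH, 100 °C
Reagents that add atoms: none
Why: Acid-catalysed intramolecular addition–elimination of the ortho phenol at the neighbouring oxygen-bearing carbon of the hydroxyquinone (vinylogous esterification, five-membered ring) should close the furan; the two ring carbons flanking the aryl-bearing carbon are interchanged by the dihydroxyquinone tautomerism, so either mode of closure gives the same 13.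

**Step 7**
Reactants: 13 2-hydroxy-7,8-dimethoxy-3-phenyldibenzo[b,d]furan-1,4-dione; 14 (4-methoxyphenyl)acetic acid
Product: 15 2-(2-hydroxy-7,8-dimethoxy-4-oxo-3-phenyldibenzo[b,d]furan-1(4H)-ylidene)-2-(4-methoxyphenyl)acetic acid γ-lactone (tri-O-methyl ether of the target)
Conditions: Ac2O, NaOAc, 120 °C
Reagents that add atoms: none
Why: Perkin–Oglialoro condensation; the mixed anhydride should O-acylate the 2-hydroxyl, and the arylacetate enolate then undergoes 5-exo aldol addition to the adjacent C-1 carbonyl (the only carbonyl next to the acylated oxygen) and dehydration, giving the butenolide and the extended quinone methide in one operation, a reaction type with close precedent for arylacetic acids on 3-aryl-2-hydroxy-1,4-quinones.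

**Step 8**
Reactants: 15 tri-O-methyl ether of the target
Product: 16 2-(2,7,8-trihydroxy-4-oxo-3-phenyldibenzo[b,d]furan-1(4H)-ylidene)-2-(4-hydroxyphenyl)acetic acid γ-lactone (CNP0139113.0)
Conditions: BBr3 (6 equiv), CH2Cl2, −78 to 0 °C; then H2O
Reagents that add atoms: none
Why: Lewis-acid cleavage of the three aryl methyl ethers by BBr3 is a standard demethylation that conjugated lactones, diaryl ketones and benzofurans tolerate at low temperature.

**Compound list**
1 | 2-hydroxy-4,5-dimethoxybenzaldehyde | O=Cc1cc(OC)c(OC)cc1O | starting material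
2 | N-acetylglycine | CC(=O)NCC(=O)O | starting material
3 | 3-acetamido-6,7-dimethoxy-2H-chromen-2-one | CC(=O)Nc1cc2cc(OC)c(OC)cc2oc1=O | intermediate
4 | 3-hydroxy-6,7-dimethoxy-2H-chromen-2-one | O=c1oc2cc(OC)c(OC)cc2cc1O | intermediate
5 | phenylpyruvic acid (2-oxo-3-phenylpropanoic acid) | O=C(O)C(=O)Cc1ccccc1 | starting material
6 | tert-butyldimethylsilyl (Z)-2-[(tert-butyldimethylsilyl)oxy]-3-phenylprop-2-enoate | CC(C)(C)[Si](C)(C)OC(=O)/C(O[Si](C)(C)C(C)(C)C)=C/c1ccccc1 | intermediate (not isolated)
7 | (Z)-2-[(tert-butyldimethylsilyl)oxy]-3-phenylprop-2-enoic acid | O=C(O)/C(O[Si](C)(C)C(C)(C)C)=C/c1ccccc1 | intermediate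
8 | 6,7-dimethoxy-2-oxo-2H-chromen-3-yl (Z)-2-[(tert-butyldimethylsilyl)oxy]-3-phenylprop-2-enoate | O=C(Oc1cc2cc(OC)c(OC)cc2oc1=O)/C(O[Si](C)(C)C(C)(C)C)=C/c1ccccc1 | intermediate
9 | 6,7-dimethoxy-2-oxo-2H-chromen-3-yl (Z)-2-hydroxy-3-phenylprop-2-enoate (formed as its enolate) | O=C(Oc1cc2cc(OC)c(OC)cc2oc1=O)/C(O)=C/c1ccccc1 | intermediate (not isolated)
10 | (E)-3-hydroxy-6-[(2-hydroxy-4,5-dimethoxyphenyl)methylidene]-4-phenyl-2H-pyran-2,5(6H)-dione | O=C1O/C(=C/c2cc(OC)c(OC)cc2O)C(=O)C(c2ccccc2)=C1O | intermediate (not isolated)
11 | methyl (E)-2-hydroxy-6-(2-hydroxy-4,5-dimethoxyphenyl)-4,5-dioxo-3-phenylhex-2-enoate | COC(=O)/C(O)=C(/c1ccccc1)C(=O)C(=O)Cc1cc(OC)c(OC)cc1O | intermediate (not isolated)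
12 | 2,5-dihydroxy-3-(2-hydroxy-4,5-dimethoxyphenyl)-6-phenylcyclohexa-2,5-diene-1,4-dione | O=C1C(O)=C(c2ccccc2)C(=O)C(O)=C1c1cc(OC)c(OC)cc1O | intermediate
13 | 2-hydroxy-7,8-dimethoxy-3-phenyldibenzo[b,d]furan-1,4-dione | O=C1C(O)=C(c2ccccc2)C(=O)c2oc3cc(OC)c(OC)cc3c21 | intermediate
14 | (4-methoxyphenyl)acetic acid | COc1ccc(CC(=O)O)cc1 | starting material
15 | 2-(2-hydroxy-7,8-dimethoxy-4-oxo-3-phenyldibenzo[b,d]furan-1(4H)-ylidene)-2-(4-methoxyphenyl)acetic acid γ-lactone | O=C1OC2=C(c3ccccc3)C(=O)c3oc4cc(OC)c(OC)cc4c3C2=C1c1ccc(OC)cc1 | intermediate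
16 | 2-(2,7,8-trihydroxy-4-oxo-3-phenyldibenzo[b,d]furan-1(4H)-ylidene)-2-(4-hydroxyphenyl)acetic acid γ-lactone (CNP0139113.0) | O=C1OC2=C(c3ccccc3)C(=O)c3oc4cc(O)c(O)cc4c3C2=C1c1ccc(O)cc1 | target

Total step count: 8.
Longest linear sequence: 7 steps (1 → 3 → 4 → 8 → 12 → 13 → 15 → 16; step 3 supplies 7 on a one-step branch).

**Steps most likely to fail**

Step 5 (proposed new method). The tether may be lost by attack of methoxide or adventitious hydroxide on the enol ester before the first C-acylation. The sequence may also stall at the pyrandione stage, because the lactone carbonyl of 10 is deactivated in its enolate form, and conjugate addition to the arylidene unit may compete. The fallback uses known chemistry, sets out from 1 and comes back at 13, making the two ring bonds one after the other. Rap–Stoermer condensation of 1 with 1-bromo-3-phenylpropan-2-one (K2CO3, acetone, reflux) should give 1-(5,6-dimethoxy-1-benzofuran-2-yl)-2-phenylethan-1-one F1. Claisen condensation of its benzylic ketone position with diethyl oxalate (NaOEt, EtOH) should give ethyl (Z)-4-(5,6-dimethoxy-1-benzofuran-2-yl)-2-hydroxy-4-oxo-3-phenylbut-2-enoate F2, the enol of the 2,4-dioxo ester. Intramolecular Friedel–Crafts acylation at benzofuran C3 (conc. H2SO4 or P2O5 in MeSO3H), the known acid cyclisation of 2,4-dioxo-3-arylbutanoates to 2-hydroxy-3-aryl-1,4-quinones, should then close the central ring and give 13.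

Step 7. Acetylation of the quinone hydroxyl may outrun transfer of the arylacetyl group, and the hot anhydride medium may degrade the quinone before the aldol closure. The fallback sets out from 13 and comes back at 15, making the C–O bond and the C=C bond in separate operations under non-acetylating conditions. O-Acylation of 13 with (4-methoxyphenyl)acetyl chloride (Et3N, CH2Cl2, 0 °C) should give 7,8-dimethoxy-1,4-dioxo-3-phenyl-1,4-dihydrodibenzo[b,d]furan-2-yl (4-methoxyphenyl)acetate F3. Soft enolisation (TiCl4, Et3N, CH2Cl2, −20 °C to rt) should then bring about the intramolecular Knoevenagel-type aldol condensation onto the C-1 carbonyl to give 15.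

Step 8. Bromide may add in conjugate fashion to the Lewis-acid-activated quinone methide, the enol lactone may be cleaved, or the ether cleavage may stop short of completion. The fallback sets out from 13 and comes back at 16, moving the demethylation in front of the lactone-forming step. BBr3 in CH2Cl2 should convert 13 into 2,7,8-trihydroxy-3-phenyldibenzo[b,d]furan-1,4-dione F4. Perkin–Oglialoro condensation of F4 with (4-hydroxyphenyl)acetic acid in Ac2O and NaOAc (all phenols acetylated in the flask) should give the tri-O-acetate of the target F5. Acid-catalysed transesterification (HCl in MeOH, rt) should then remove the three acetates and give 16 without Lewis acid or strong base.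

**Further compounds**
F1 | step 5 | 1-(5,6-dimethoxy-1-benzofuran-2-yl)-2-phenylethan-1-one | O=C(Cc1ccccc1)c1cc2cc(OC)c(OC)cc2o1
F2 | step 5 | ethyl (Z)-4-(5,6-dimethoxy-1-benzofuran-2-yl)-2-hydroxy-4-oxo-3-phenylbut-2-enoate | CCOC(=O)/C(O)=C(\c1ccccc1)C(=O)c1cc2cc(OC)c(OC)cc2o1
F3 | step 7 | 7,8-dimethoxy-1,4-dioxo-3-phenyl-1,4-dihydrodibenzo[b,d]furan-2-yl (4-methoxyphenyl)acetate | COc1ccc(CC(=O)OC2=C(c3ccccc3)C(=O)c3oc4cc(OC)c(OC)cc4c3C2=O)cc1
F4 | step 8 | 2,7,8-trihydroxy-3-phenyldibenzo[b,d]furan-1,4-dione | O=C1C(O)=C(c2ccccc2)C(=O)c2oc3cc(O)c(O)cc3c21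
F5 | step 8 | 2-(7,8-diacetoxy-2-hydroxy-4-oxo-3-phenyldibenzo[b,d]furan-1(4H)-ylidene)-2-(4-acetoxyphenyl)acetic acid γ-lactone | O=C1OC2=C(c3ccccc3)C(=O)c3oc4cc(OC(C)=O)c(OC(C)=O)cc4c3C2=C1c1ccc(OC(C)=O)cc1
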